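**Plan**

- Retrosynthesis: the three silicon groups come off last. The C2–O(aryl) bond is cut to a 2-sulfonylchromone and a hydroquinone monosilyl ether. Ring C is cut at O1–C2 and C2–C3 (C2 from CS2) to a 2-hydroxyacetophenone, and the acetyl group at C4a–C4 and C4–C3 (formaldehyde, then a methyl Grignard reagent).
- Ring A is cut at C8a–C8 and C7–C6 into a 3-alkoxycyclobutenone and a prenyl siloxyalkyne. The enabling feature is that ring A is a phloroglucinol with oxygen on C5, C7 and C8a and the prenyl group on C8 between C7–O and C8a–O. A vinylketene/siloxyalkyne benzannulation delivers this pattern with the three oxygens already differentiated (free OH on C8a, silyl ether on C7, alkyl ether on C5).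
- Forward: ring A (step 3), acetyl group on C4a (steps 4–6), ring C through the free C8a–OH (steps 7–8), sulfone activation and attachment of ring B through oxygen (steps 9–10), global desilylation (step 11).
- Stereochemistry: the target has no stereocentre and no stereogenic alkene. The carbinol centre of 16 is racemic and is erased by oxidation.

Key step: step 3

Assumption: 19 is drawn as its 4-hydroxy-2-thione tautomer, and ethyl 4-methylpent-3-enoate and 4-(tert-butyldimethylsilyloxy)phenol are treated as purchasable.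

**Route**

Step 1
Reactants: 1 3-ethoxycyclobut-2-en-1-one; 2 2-(trimethylsilyl)ethanol
Product: 3 3-[2-(trimethylsilyl)ethoxy]cyclobut-2-en-1-one
Conditions: 2 (4 equiv), pyridinium p-toluenesulfonate (5 mol%), PhMe, 40 °C, reduced pressure (EtOH removed)
Reagents that add atoms: none
Why: Acid-catalysed transetherification of a vinylogous ester (addition of the alcohol to the protonated enone, loss of ethanol) is an equilibrium that removal of the volatile ethanol should drive to 3, and the mild pyridinium acid should spare the strained ring and the β-silyl alcohol.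

Step 2
Reactants: 4 ethyl 4-methylpent-3-enoate; 5 triisopropylsilyl chloride
Product: 8 triisopropyl[(5-methylhex-4-en-1-yn-1-yl)oxy]silane, via lithium dibromo enolate 6 (not isolated), via lithium ynolate 7 (not isolated)
Conditions: CH2Br2, lithium 2,2,6,6-tetramethylpiperidide, THF, −78 °C; then 4; LiN(SiMe3)2, −78 °C; n-BuLi, −78 → 0 °C; then 5, −78 °C → rt
Reagents that add atoms: dibromomethane, BrCBr
Why: This is the Kowalski ester homologation stopped at the ynolate: dibromomethyllithium acylates on the ester, enolate 6 undergoes bromine–lithium exchange and 1,2-shift of the prenyl group to ynolate 7, and the bulky silyl chloride should trap 7 on oxygen, the standard entry to triisopropylsilyloxyalkynes.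

Step 3
Reactants: 3 3-[2-(trimethylsilyl)ethoxy]cyclobut-2-en-1-one; 8 triisopropyl[(5-methylhex-4-en-1-yn-1-yl)oxy]silane
Product: 13 2-(3-methylbut-2-enyl)-3-(triisopropylsilyloxy)-5-[2-(trimethylsilyl)ethoxy]phenol, via vinylketene 9 (not isolated), via vinylcyclobutenone 10 (not isolated), via dienylketene 11 (not isolated), via cyclohexadienone 12 (not isolated)
Conditions: 3 (1 equiv), 8 (1.3 equiv), degassed PhMe, 80 °C then 110 °C, sealed vessel
Reagents that add atoms: none
Why: This is a Danheiser benzannulation in its cyclobutenone/siloxyalkyne form: thermal 4π electrocyclic opening of 3 should give vinylketene 9, which adds across the ynol ether of 8 in a [2+2] cycloaddition to cyclobutenone 10, and 10 opens (4π) to dienylketene 11, which cyclises to dienone 12 and tautomerises to phenol 13. The [2+2] step makes C8a–C8 and C7–C6 (chromone numbering), and ring A then closes at C8a–C4a by a thermal disrotatory 6π electrocyclisation, a pericyclic closure of a six-membered carbocycle. The closest known reactions are the benzannulations of 3-alkyl- and 3-arylcyclobutenones with triisopropylsilyloxyalkynes at about 80 °C, which give resorcinol monosilyl ethers. The selectivity required is the regiochemistry of the [2+2] step, and the polarised siloxyalkyne secures it, because its nucleophilic prenyl-bearing carbon attacks the electrophilic ketene carbonyl carbon, so that this carbon becomes C8a–OH with the prenyl group ortho to it and the silyloxy carbon becomes C7. The ketene should choose the ynol ether over the far less nucleophilic prenyl alkene, and the neutral medium keeps both silicon groups in place. No stereocentre survives the step, since the one in 10 disappears on ring opening.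

Step 4
Reactants: 13 2-(3-methylbut-2-enyl)-3-(triisopropylsilyloxy)-5-[2-(trimethylsilyl)ethoxy]phenol
Product: 15 2-hydroxy-3-(3-methylbut-2-enyl)-4-(triisopropylsilyloxy)-6-[2-(trimethylsilyl)ethoxy]benzaldehyde, via hydroxymethylphenol 14 (not isolated)
Conditions: MgCl2, Et3N, (CH2O)n, MeCN, 80 °C; 1 M HCl, 0 °C
Reagents that add atoms: paraformaldehyde (as formaldehyde), C=O
Why: In this magnesium-mediated ortho-formylation (Casnati–Skattebøl reaction) the chloromagnesium phenoxide delivers formaldehyde only to the carbon ortho to the free hydroxyl, which is C4a because C8 is blocked, and a second formaldehyde oxidises hydroxymethyl intermediate 14 to the aldehyde.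

Step 5
Reactants: 15 2-hydroxy-3-(3-methylbut-2-enyl)-4-(triisopropylsilyloxy)-6-[2-(trimethylsilyl)ethoxy]benzaldehyde
Product: 16 2-(1-hydroxyethyl)-6-(3-methylbut-2-enyl)-5-(triisopropylsilyloxy)-3-[2-(trimethylsilyl)ethoxy]phenol (racemic)
Conditions: MeMgBr (3 equiv), THF, −78 → 0 °C; aq. NH4Cl; used without chromatography
Reagents that add atoms: methylmagnesium bromide, C[Mg]Br
Why: Grignard addition to the aldehyde follows deprotonation of the phenol, and the new carbinol centre forms without control as a racemate, which does not matter because the next step oxidises it.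

Step 6
Reactants: 16 2-(1-hydroxyethyl)-6-(3-methylbut-2-enyl)-5-(triisopropylsilyloxy)-3-[2-(trimethylsilyl)ethoxy]phenol
Product: 17 1-{2-hydroxy-3-(3-methylbut-2-enyl)-4-(triisopropylsilyloxy)-6-[2-(trimethylsilyl)ethoxy]phenyl}ethanone
Conditions: activated MnO2 (excess), CH2Cl2, rt
Reagents that add atoms: none
Why: Manganese dioxide oxidation is selective for benzylic alcohols and should leave the prenyl alkene, the phenol and the silyl ethers alone, giving the hydrogen-bonded ortho-hydroxy ketone.

Step 7
Reactants: 17 1-{2-hydroxy-3-(3-methylbut-2-enyl)-4-(triisopropylsilyloxy)-6-[2-(trimethylsilyl)ethoxy]phenyl}ethanone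
Product: 19 4-hydroxy-8-(3-methylbut-2-enyl)-7-(triisopropylsilyloxy)-5-[2-(trimethylsilyl)ethoxy]-2H-chromene-2-thione, via oxodithioic acid 18 (not isolated)
Conditions: NaH (4 equiv), CS2 (3 equiv), THF, 0 → 40 °C; 1 M HCl, 0 °C
Reagents that add atoms: carbon disulfide, S=C=S
Why: Claisen-type condensation of the ketone enolate with carbon disulfide gives β-oxodithioate 18, which on acidification should cyclise through the only free phenol (C8a–OH) with loss of hydrogen sulfide, the established route from 2-hydroxyacetophenones to 4-hydroxy-2H-chromene-2-thiones.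

Step 8
Reactants: 19 4-hydroxy-8-(3-methylbut-2-enyl)-7-(triisopropylsilyloxy)-5-[2-(trimethylsilyl)ethoxy]-2H-chromene-2-thione
Product: 20 8-(3-methylbut-2-enyl)-2-(methylsulfanyl)-7-(triisopropylsilyloxy)-5-[2-(trimethylsilyl)ethoxy]-4H-chromen-4-one
Conditions: MeI (1.1 equiv), K2CO3, acetone, rt
Reagents that add atoms: iodomethane, CI
Why: S-alkylation of the ambident thione anion by the soft electrophile iodomethane (thio-Williamson alkylation) should give the 2-(methylsulfanyl)chromone.

Step 9
Reactants: 20 8-(3-methylbut-2-enyl)-2-(methylsulfanyl)-7-(triisopropylsilyloxy)-5-[2-(trimethylsilyl)ethoxy]-4H-chromen-4-one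
Product: 21 8-(3-methylbut-2-enyl)-2-(methylsulfonyl)-7-(triisopropylsilyloxy)-5-[2-(trimethylsilyl)ethoxy]-4H-chromen-4-one
Conditions: (NH4)6Mo7O24·4H2O (10 mol%), 30% aq. H2O2, EtOH/THF, 0 °C → rt
Reagents that add atoms: hydrogen peroxide, OO
Why: Molybdate-catalysed peroxide oxidation of a sulfide to the sulfone is the method routinely used in the presence of trisubstituted alkenes, because the peroxomolybdate oxidises sulfur much faster than an isolated C=C bond.

Step 10
Reactants: 21 8-(3-methylbut-2-enyl)-2-(methylsulfonyl)-7-(triisopropylsilyloxy)-5-[2-(trimethylsilyl)ethoxy]-4H-chromen-4-one; 22 4-(tert-butyldimethylsilyloxy)phenol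
Product: 23 2-[4-(tert-butyldimethylsilyloxy)phenoxy]-8-(3-methylbut-2-enyl)-7-(triisopropylsilyloxy)-5-[2-(trimethylsilyl)ethoxy]-4H-chromen-4-one
Conditions: 22 (1.2 equiv), K2CO3, MeCN, 0 °C → rt
Reagents that add atoms: none
Why: Nucleophilic vinylic substitution by addition–elimination at C2, with the phenoxide adding to the doubly activated carbon and methanesulfinate leaving, is the known way from 2-sulfonyl- and 2-sulfinylchromones to 2-aryloxychromones.

Step 11
Reactants: 23 2-[4-(tert-butyldimethylsilyloxy)phenoxy]-8-(3-methylbut-2-enyl)-7-(triisopropylsilyloxy)-5-[2-(trimethylsilyl)ethoxy]-4H-chromen-4-one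
Product: 24 Epimedonin G [5,7-dihydroxy-2-(4-hydroxyphenoxy)-8-(3-methylbut-2-enyl)-4H-chromen-4-one]
Conditions: Bu4NF (6 equiv), THF/DMF, 0 → 45 °C; aq. NH4Cl
Reagents that add atoms: none
Why: Fluoride-mediated desilylation should cleave both aryl silyl ethers and attack the trimethylsilyl group of the 2-(trimethylsilyl)ethyl ether, which fragments to ethene and the C5 phenoxide (β-elimination), so one reagent frees all three hydroxyls without acid that could cyclise the prenyl group onto a neighbouring phenol.

**Compound list**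

1 | 3-ethoxycyclobut-2-en-1-one | CCOC1=CC(=O)C1 | starting material
2 | 2-(trimethylsilyl)ethanol | C[Si](C)(C)CCO | starting material
3 | 3-[2-(trimethylsilyl)ethoxy]cyclobut-2-en-1-one | C[Si](C)(C)CCOC1=CC(=O)C1 | intermediate
4 | ethyl 4-methylpent-3-enoate | CCOC(=O)CC=C(C)C | starting material
5 | triisopropylsilyl chloride | CC(C)[Si](Cl)(C(C)C)C(C)C | starting material
6 | lithium 1,1-dibromo-5-methylhexa-1,4-dien-2-olate (not isolated) | [Li+].[O-]C(CC=C(C)C)=C(Br)Br | intermediate
7 | lithium 5-methylhex-4-en-1-yn-1-olate (not isolated) | [Li+].[O-]C#CCC=C(C)C | intermediate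
8 | triisopropyl[(5-methylhex-4-en-1-yn-1-yl)oxy]silane | CC(C)=CCC#CO[Si](C(C)C)(C(C)C)C(C)C | intermediate
9 | 3-[2-(trimethylsilyl)ethoxy]buta-1,3-dien-1-one, the vinylketene (not isolated) | C=C(OCC[Si](C)(C)C)C=C=O | intermediate
10 | 2-(3-methylbut-2-enyl)-3-(triisopropylsilyloxy)-4-{1-[2-(trimethylsilyl)ethoxy]ethenyl}cyclobut-2-en-1-one, racemic (not isolated) | CC(C)=CCC1=C(O[Si](C(C)C)(C(C)C)C(C)C)C(C(=C)OCC[Si](C)(C)C)C1=O | intermediate
11 | (3E)-2-(3-methylbut-2-enyl)-3-(triisopropylsilyloxy)-5-[2-(trimethylsilyl)ethoxy]hexa-1,3,5-trien-1-one, C2 and C5 cis across C3=C4 (not isolated) | O=C=C(CC=C(C)C)/C(O[Si](C(C)C)(C(C)C)C(C)C)=C\C(=C)OCC[Si](C)(C)C | intermediate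
12 | 2-(3-methylbut-2-enyl)-3-(triisopropylsilyloxy)-5-[2-(trimethylsilyl)ethoxy]cyclohexa-2,4-dien-1-one (not isolated) | CC(C)=CCC1=C(O[Si](C(C)C)(C(C)C)C(C)C)C=C(OCC[Si](C)(C)C)CC1=O | intermediate
13 | 2-(3-methylbut-2-enyl)-3-(triisopropylsilyloxy)-5-[2-(trimethylsilyl)ethoxy]phenol | CC(C)=CCc1c(O)cc(OCC[Si](C)(C)C)cc1O[Si](C(C)C)(C(C)C)C(C)C | intermediate
14 | 2-(hydroxymethyl)-6-(3-methylbut-2-enyl)-5-(triisopropylsilyloxy)-3-[2-(trimethylsilyl)ethoxy]phenol (not isolated) | CC(C)=CCc1c(O)c(CO)c(OCC[Si](C)(C)C)cc1O[Si](C(C)C)(C(C)C)C(C)C | intermediate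
15 | 2-hydroxy-3-(3-methylbut-2-enyl)-4-(triisopropylsilyloxy)-6-[2-(trimethylsilyl)ethoxy]benzaldehyde | CC(C)=CCc1c(O)c(C=O)c(OCC[Si](C)(C)C)cc1O[Si](C(C)C)(C(C)C)C(C)C | intermediate
16 | 2-(1-hydroxyethyl)-6-(3-methylbut-2-enyl)-5-(triisopropylsilyloxy)-3-[2-(trimethylsilyl)ethoxy]phenol, racemic | CC(C)=CCc1c(O)c(C(C)O)c(OCC[Si](C)(C)C)cc1O[Si](C(C)C)(C(C)C)C(C)C | intermediate
17 | 1-{2-hydroxy-3-(3-methylbut-2-enyl)-4-(triisopropylsilyloxy)-6-[2-(trimethylsilyl)ethoxy]phenyl}ethanone | CC(C)=CCc1c(O)c(C(C)=O)c(OCC[Si](C)(C)C)cc1O[Si](C(C)C)(C(C)C)C(C)C | intermediate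
18 | 3-{2-hydroxy-3-(3-methylbut-2-enyl)-4-(triisopropylsilyloxy)-6-[2-(trimethylsilyl)ethoxy]phenyl}-3-oxopropanedithioic acid, present as its sodium salt until acidification (not isolated) | CC(C)=CCc1c(O)c(C(=O)CC(=S)S)c(OCC[Si](C)(C)C)cc1O[Si](C(C)C)(C(C)C)C(C)C | intermediate
19 | 4-hydroxy-8-(3-methylbut-2-enyl)-7-(triisopropylsilyloxy)-5-[2-(trimethylsilyl)ethoxy]-2H-chromene-2-thione | CC(C)=CCc1c(O[Si](C(C)C)(C(C)C)C(C)C)cc(OCC[Si](C)(C)C)c2c(O)cc(=S)oc12 | intermediate
20 | 8-(3-methylbut-2-enyl)-2-(methylsulfanyl)-7-(triisopropylsilyloxy)-5-[2-(trimethylsilyl)ethoxy]-4H-chromen-4-one | CC(C)=CCc1c(O[Si](C(C)C)(C(C)C)C(C)C)cc(OCC[Si](C)(C)C)c2c(=O)cc(SC)oc12 | intermediate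
21 | 8-(3-methylbut-2-enyl)-2-(methylsulfonyl)-7-(triisopropylsilyloxy)-5-[2-(trimethylsilyl)ethoxy]-4H-chromen-4-one | CC(C)=CCc1c(O[Si](C(C)C)(C(C)C)C(C)C)cc(OCC[Si](C)(C)C)c2c(=O)cc(S(C)(=O)=O)oc12 | intermediate
22 | 4-(tert-butyldimethylsilyloxy)phenol | CC(C)(C)[Si](C)(C)Oc1ccc(O)cc1 | starting material
23 | 2-[4-(tert-butyldimethylsilyloxy)phenoxy]-8-(3-methylbut-2-enyl)-7-(triisopropylsilyloxy)-5-[2-(trimethylsilyl)ethoxy]-4H-chromen-4-one | CC(C)=CCc1c(O[Si](C(C)C)(C(C)C)C(C)C)cc(OCC[Si](C)(C)C)c2c(=O)cc(Oc3ccc(O[Si](C)(C)C(C)(C)C)cc3)oc12 | intermediate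
24 | Epimedonin G, 5,7-dihydroxy-2-(4-hydroxyphenoxy)-8-(3-methylbut-2-enyl)-4H-chromen-4-one | CC(C)=CCc1c(O)cc(O)c2c(=O)cc(Oc3ccc(O)cc3)oc12 | target

**Step count**

Total: 11 steps. Longest linear sequence: 10 steps (step 1 or step 2, then steps 3 to 11).

**Steps most likely to fail**

1. Step 3. The donor-stabilised cyclobutenone may open to the vinylketene only at temperatures at which the siloxyalkyne rearranges by 1,3-silyl shift to a silylketene, and the vinylketene may acylate the phenol as it forms. The fallback makes the same vinylketene without heat, by 1,4-dehydrochlorination of an acid chloride. It sets out from 2-(trimethylsilyl)ethanol 2 and siloxyalkyne 8 and comes back at vinylketene 9 in the flask, and so at phenol 13. PMe3-catalysed conjugate addition of 2 to commercial ethyl but-2-ynoate should give ethyl (E)-3-[2-(trimethylsilyl)ethoxy]but-2-enoate F1. LiOH in aqueous THF would give (E)-3-[2-(trimethylsilyl)ethoxy]but-2-enoic acid F2, and oxalyl chloride with catalytic DMF would give (E)-3-[2-(trimethylsilyl)ethoxy]but-2-enoyl chloride F3. Et3N added to F3 and 8 in CH2Cl2 at 0 °C → rt should release 9 by loss of HCl across the γ-methyl group, and 8 traps it as cyclobutenone 10. Brief warming to 80 °C in PhMe then carries 10 through 11 and 12 to 13.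

2. Step 2. Dibromomethyllithium may deprotonate the doubly activated α-CH2 of the β,γ-unsaturated ester instead of adding to its carbonyl group, and the skipped double and triple bonds may migrate under the strongly basic warm-up. The fallback makes the ynolate by oxidising an acetylide instead of by rearrangement. It sets out from ester 4 and comes back at ynolate 7, which is silylated with 5 to 8 as in step 2. i-Bu2AlH in CH2Cl2 at −78 °C should reduce 4 to 4-methylpent-3-enal F4. Corey–Fuchs olefination (CBr4, PPh3, Zn, CH2Cl2, 0 °C) would give 1,1-dibromo-5-methylhexa-1,4-diene F5. n-BuLi (2 equiv, THF, −78 °C) would give lithium 5-methylhex-4-en-1-ynide F6, and LiOOt-Bu (from t-BuOOH and LiN(SiMe3)2, −78 → 0 °C) would transfer oxygen to the acetylide carbon to give 7.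

3. Step 11. The aryl 2-(trimethylsilyl)ethyl ether may fragment slowly, and the forcing fluoride conditions then needed may exchange the 2-aryloxy group (a vinylogous carbonate) at C2. The fallback splits the deprotection into two stages and uses a chelating Lewis acid for the last ether. It sets out from 23 and comes back at target 24. Bu4NF buffered with AcOH in THF at 0 °C should remove only the two aryl silyl ethers and give 7-hydroxy-2-(4-hydroxyphenoxy)-8-(3-methylbut-2-enyl)-5-[2-(trimethylsilyl)ethoxy]-4H-chromen-4-one F7. MgBr2·OEt2 in Et2O/MeNO2 at rt, bound between the C4 carbonyl and O5, should then cleave the 2-(trimethylsilyl)ethyl ether to 24 without protic acid.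

**Further compounds**

F1 | step 3 | ethyl (E)-3-[2-(trimethylsilyl)ethoxy]but-2-enoate | CCOC(=O)/C=C(/OCC[Si](C)(C)C)C
F2 | step 3 | (E)-3-[2-(trimethylsilyl)ethoxy]but-2-enoic acid | OC(=O)/C=C(/OCC[Si](C)(C)C)C
F3 | step 3 | (E)-3-[2-(trimethylsilyl)ethoxy]but-2-enoyl chloride | ClC(=O)/C=C(/OCC[Si](C)(C)C)C
F4 | step 2 | 4-methylpent-3-enal | CC(C)=CCC=O
F5 | step 2 | 1,1-dibromo-5-methylhexa-1,4-diene | CC(C)=CCC=C(Br)Br
F6 | step 2 | lithium 5-methylhex-4-en-1-ynide | [Li]C#CCC=C(C)C
F7 | step 11 | 7-hydroxy-2-(4-hydroxyphenoxy)-8-(3-methylbut-2-enyl)-5-[2-(trimethylsilyl)ethoxy]-4H-chromen-4-one | CC(C)=CCc1c(O)cc(OCC[Si](C)(C)C)c2c(=O)cc(Oc3ccc(O)cc3)oc12
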